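**Retrosynthetic overview**

1. Numbering (daucane): ring A = C1 (quaternary, CH3), C2 (OAc), C3, C4 (OH, iPr), C5 (fusion CH). Ring B = C1, C5, C6 (O-anisoyl), C7, C8(CH3)=C9, C10. β is the face of the C1 methyl. Feature used: in ring B the alkene C8=C9 and the enol C5=C6 of a C6 ketone flank the single methylene C7 as a skipped 1,4-diene. This is the retron of a cis-divinylcyclopropane C6-C7-C8 whose outer alkene ends are C1 and C10.
2. The C6 anisate and C2 acetate are removed first. The 6α-carbinol comes from the C6 ketone by hydride delivered from the 4β-OH, and the trans fusion (H5 α) comes from equilibration of that ketone.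
3. Key disconnection: a retro-[3,3] shift opens C1-C10 and re-forms C6-C8. Taking C7 out of the cyclopropane as CH2 then leaves a monocyclic trienol silyl ether.
4. The trienol ether comes from the tigloyl ketone by γ-deprotonation, and the ketone from a C5 vinyllithium plus the tiglic Weinreb amide. The ring A centres are set by relay: C2 of (R)-4-silyloxycyclopentenone steers isopropyl onto C4, and the C4-OH then steers hydride back onto C2.
5. Ring order: ring A is bought, the cyclopropane is transient, and ring B closes last.

Key step: step 12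

Assumption: (R)-4-(tert-butyldimethylsilyloxy)cyclopent-2-en-1-one is taken as a commercial single enantiomer. Metal alkoxides and adducts that are only protonated or collapse on aqueous work-up are not numbered.

**Step 1**
Reactants: 1 (R)-4-(tert-butyldimethylsilyloxy)cyclopent-2-en-1-one; 2 methylmagnesium bromide
Product: 3 [(3R,4R)-4-(tert-butyldimethylsilyloxy)-3-methylcyclopent-1-en-1-yl]oxytrimethylsilane
Conditions: MeMgBr, CuBr·SMe2 (10 mol %), Me3SiCl, THF, −78 °C
Reagents that add atoms: methylmagnesium bromide, C[Mg]Br; chlorotrimethylsilane, C[Si](C)(C)Cl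
Why: Copper-catalysed, chlorosilane-accelerated conjugate addition: methyl should enter C1 anti to the C2 silyl ether, and the enolate is caught as its silyl enol ether before it can expel the β-silyloxy group, the new C1 centre being only transient.

**Step 2**
Reactants: 3 silyl enol ether
Product: 4 (R)-4-(tert-butyldimethylsilyloxy)-3-methylcyclopent-2-en-1-one
Conditions: Pd(OAc)2 (1.05 equiv), MeCN, rt
Reagents that add atoms: none
Why: Saegusa-Ito oxidation: the palladium enolate at C5 has only H1 available for syn β-hydride elimination, so the enone returns with C1 methylated and C2 untouched under neutral conditions.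

**Step 3**
Reactants: 4 methyl enone
Product: 6 (R)-2-bromo-4-(tert-butyldimethylsilyloxy)-3-methylcyclopent-2-en-1-one, via trans-2,3-dibromide 5 (not isolated)
Conditions: Br2, CH2Cl2, −78 → 0 °C; then Et3N, 0 °C → rt
Reagents that add atoms: bromine, BrBr
Why: Bromine addition followed by amine-induced E1cB loss of HBr (H5 is the only acidic proton next to a bromide) is the standard α-bromination of a β-substituted cyclopentenone and puts the metalation handle on C5.

**Step 4**
Reactants: 6 bromoenone; 7 isopropylmagnesium chloride
Product: 8 (1R,4R)-2-bromo-4-(tert-butyldimethylsilyloxy)-1-isopropyl-3-methylcyclopent-2-en-1-ol (OH and OSi cis)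
Conditions: CeCl3 (dried), iPrMgCl, THF, −78 °C; aq NH4Cl
Reagents that add atoms: isopropylmagnesium chloride, CC(C)[Mg]Cl
Why: Organocerium 1,2-addition: the weakly basic reagent suppresses enolisation, β-hydride reduction and halogen-metal exchange, and attack on the flat enone anti to the β silyl ether at C2 should place isopropyl α and the hydroxyl β (4R).

**Step 5**
Reactants: 8 silyl ether
Product: 9 (1R,4R)-2-bromo-1-isopropyl-3-methylcyclopent-2-ene-1,4-diol (cis diol)
Conditions: Bu4NF, THF, 0 °C → rt
Reagents that add atoms: none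
Why: Fluoride desilylation frees the C2 carbinol, whose relay task is finished, without touching the vinyl bromide or the tertiary alcohol.

**Step 6**
Reactants: 9 cis diol
Product: 10 (R)-3-bromo-4-hydroxy-4-isopropyl-2-methylcyclopent-2-en-1-one
Conditions: Dess-Martin periodinane, CH2Cl2, 0 °C → rt
Reagents that add atoms: none
Why: Dess-Martin oxidation can only take the secondary allylic alcohol, so C2 becomes trigonal while C4 is kept.

**Step 7**
Reactants: 10 hydroxy bromoenone
Product: 11 (1R,4S)-2-bromo-1-isopropyl-3-methylcyclopent-2-ene-1,4-diol (trans diol)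
Conditions: Me4NBH(OAc)3, MeCN/AcOH, −30 → 0 °C
Reagents that add atoms: none
Why: Evans-Saksena hydroxyl-directed reduction: boron bound to the 4β-oxygen hands hydride to the β face of C2, which is also the face anti to isopropyl, so both effects should give the 2α-alcohol (2S, trans to 4-OH, cis to isopropyl) by 1,2-reduction.

**Step 8**
Reactants: 11 trans diol
Product: 12 (1R,4S)-2-bromo-4-(tert-butyldimethylsilyloxy)-1-isopropyl-3-methylcyclopent-2-en-1-ol
Conditions: TBSCl, imidazole, DMF, 0 °C → rt
Reagents that add atoms: tert-butyldimethylsilyl chloride, CC(C)(C)[Si](C)(C)Cl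
Why: Silylation with the chloride and imidazole distinguishes the secondary allylic hydroxyl from the hindered tertiary one, which must stay free as the later directing group.

**Step 9**
Reactants: 13 tiglic acid
Product: 15 (E)-N-methoxy-N,2-dimethylbut-2-enamide, via N-tigloylimidazole 14 (not isolated)
Conditions: 1,1'-carbonyldiimidazole, CH2Cl2, rt; then MeNH(OMe)·HCl
Reagents that add atoms: N,O-dimethylhydroxylamine hydrochloride, CNOC.Cl
Why: Acyl imidazolide activation and aminolysis (Weinreb amide formation) proceed without isomerising the (E)-alkene.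

**Step 10**
Reactants: 12 vinyl bromide; 15 Weinreb amide
Product: 17 (E)-1-[(3S,5R)-3-(tert-butyldimethylsilyloxy)-5-hydroxy-5-isopropyl-2-methylcyclopent-1-en-1-yl]-2-methylbut-2-en-1-one, via dilithio alkoxide-vinyllithium 16 (not isolated)
Conditions: t-BuLi (3.2 equiv), THF, −78 °C; then 15, −78 → −20 °C; aq NH4Cl
Reagents that add atoms: Weinreb amide 15, C/C=C(\C)C(=O)N(C)OC
Why: Deprotonation, bromine-lithium exchange and Weinreb ketone synthesis: the ring vinyllithium cannot eliminate the neighbouring alkoxide, it lies trans to the C2 silyloxy carbon so that silyl migration is not possible, and the chelated adduct stops at the ketone stage.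

**Step 11**
Reactants: 17 dienone
Product: 19 (1R,4S)-4-(tert-butyldimethylsilyloxy)-2-[(1E)-1-(tert-butyldimethylsilyloxy)-2-methylbuta-1,3-dien-1-yl]-1-isopropyl-3-methylcyclopent-2-en-1-ol, via disodium alkoxide-dienolate 18 (not isolated)
Conditions: NaN(SiMe3)2 (2.3 equiv), THF, −78 °C; TBSCl (1.15 equiv), −78 → −30 °C; pH 7 buffer; Et3N-washed silica, kept cold
Reagents that add atoms: tert-butyldimethylsilyl chloride, CC(C)(C)[Si](C)(C)Cl
Why: Vinylogous (γ) deprotonation of the tigloyl enone and O-silylation of the extended enolate, as in the making of silyl dienol ethers from tiglates: the first equivalent of base parks the hindered C4 hydroxyl as an alkoxide that TBSCl does not silylate in the cold, only the tigloyl alkene is coplanar with the carbonyl (the tetrasubstituted ring alkene is twisted out, so the C1 methyl and H2 stay untouched), and deprotonation from the preferred s-trans rotamer (C8 methyl next to O, H9 next to the ring) should fix the (E) geometry with C9 cis to C5.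

**Step 12**
Reactants: 19 trienol silyl ether; 20 diiodomethane
Product: 23 (1R,2S,4R)-2α,6-bis(tert-butyldimethylsilyloxy)-4β-hydroxydauca-5,8-diene, via iodomethylzinc alkoxide 21 (not isolated), via cis-divinylcyclopropane zinc alkoxide 22 (not isolated)
Conditions: Et2Zn (2.2 equiv), CH2I2 (2.0 equiv), PhMe, −20 → 0 °C; pyridine; then rt → 60 °C; aq NaHCO3, Et3N-washed silica
Reagents that add atoms: diiodomethane, ICI
Why: Et2Zn converts the 4β-hydroxyl into a zinc alkoxide that takes up CH2I2 as an iodomethylzinc group (21), and Simmons-Smith (Furukawa) methylene transfer, a concerted [2+1] closure of the three-membered ring, forms C6-C7 and C7-C8 at the silyl enol ether. Since C5 and C9 are cis on that alkene, 22 is a cis-divinylcyclopropane, and on gentle warming it should undergo the divinylcyclopropane-cycloheptadiene (strain-driven Cope) rearrangement through the endo boat transition state, which breaks C6-C8, forms C1-C10 and so closes ring B pericyclically with both ring alkenes (C8=C9 and the enol ether C5=C6) cis. The closest known reactions are cyclopropanation of silyloxydienes at the oxygenated double bond, hydroxyl-directed cyclopropanation of homoallylic alcohols, methylene addition to the central bond of cis-hexatrienes, and cis-divinylcyclopropane shifts that build quaternary carbons. C1, the only lasting new stereocentre, is set by relay: the crowded diene is twisted about C5-C6 with C8 and its vinyl group on the β side (away from isopropyl and the C2 silyl ether), the β alkoxide delivers CH2 to the alkene face that looks toward C4, and after a half turn about C5-C6 the boat geometry can only bring C10 to the α face of C1, leaving the methyl β (1R). The step needs chemoselectivity for C6=C8, which rests on its enol ether nucleophilicity against the unactivated vinyl C9=C10 and the more encumbered, non-oxygenated C5=C1, and on offering little more than one transferable methylene. Pyridine destroys excess carbenoid and ties up zinc iodide before warming, so that the siloxycyclopropane is not opened and the new alkenes of 23 are not attacked; the α silyl ether at C2 can slow the shift but cannot change its sense.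

**Step 13**
Reactants: 23 hydroazulene enol ether
Product: 24 (1R,2S,4R)-2α,6-bis(tert-butyldimethylsilyloxy)-4β-(triethylsilyloxy)dauca-5,8-diene
Conditions: Et3SiOTf, 2,6-lutidine, CH2Cl2, −78 → −20 °C
Reagents that add atoms: triethylsilyl triflate, CC[Si](CC)(CC)OS(=O)(=O)C(F)(F)F
Why: Silyl triflate-lutidine silylation of a hindered tertiary alcohol under basic conditions: capping O4 shuts the retro-aldol path of the coming β-hydroxy ketone, and acid is avoided because a C4 hydroxyl allylic to the C5=C6 enol ether would ionise with loss of the C4 oxygen (Stork-Danheiser-type enone formation).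

**Step 14**
Reactants: 24 tris-silyl ether
Product: 26 (1R,2S,4R,5R)-2α-(tert-butyldimethylsilyloxy)-4β-(triethylsilyloxy)dauc-8-en-6-one (H5 α; trans-fused), via cis-fused 5-epi ketone 25 (not isolated)
Conditions: Bu4NF, AcOH (1:1.2), THF, −20 → 0 °C; then K2CO3, MeOH, 0 °C → rt
Reagents that add atoms: none
Why: Buffered fluoride cleaves only the enol silyl ether, protonation is expected from the convex β face to give cis-fused 25, and carbonate in methanol then equilibrates C5 through the enolate to the trans-fused ketone, in which C6 stands trans to the isopropyl group on the neighbouring C4 (thermodynamic control), reprotonation in the protic medium outrunning loss of silanolate.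

**Step 15**
Reactants: 26 trans-fused ketone
Product: 27 (1R,2S,4R,5R)-2α,4β-dihydroxydauc-8-en-6-one
Conditions: HF·pyridine, pyridine, THF, 0 °C → rt
Reagents that add atoms: none
Why: Si-O cleavage with buffered HF removes the tertiary triethylsilyl ether and the neopentyl-type secondary silyl ether in one operation under conditions that β-hydroxy ketones and trisubstituted alkenes tolerate, and C5 already holds its more stable configuration.

**Step 16**
Reactants: 27 dihydroxy ketone
Product: 28 (1R,2S,4R,5R)-2α-acetoxy-4β-hydroxydauc-8-en-6-one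
Conditions: Ac2O, pyridine, DMAP (cat.), CH2Cl2, 0 °C → rt
Reagents that add atoms: acetic anhydride, CC(=O)OC(C)=O
Why: DMAP-catalysed acetylation reaches only the secondary 2α-hydroxyl, the tertiary 4-OH being inert, so the two ester sites are told apart by the order of events.

**Step 17**
Reactants: 28 acetoxy ketone
Product: 29 (1R,2S,4R,5S,6S)-2α-acetoxydauc-8-ene-4β,6α-diol
Conditions: Me4NBH(OAc)3, MeCN/AcOH, −25 → 0 °C
Reagents that add atoms: none
Why: Evans-Saksena reduction: in the trans-fused ketone C6 is cis to the 4β-oxygen, the only hydroxyl left, so the acetoxyborohydride bound there delivers hydride to the carbonyl face turned toward C4 and should give H6 β and the 6α-alcohol (6S), while the reagent does not reduce a ketone it cannot reach intramolecularly.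

**Step 18**
Reactants: 29 diol monoacetate; 30 p-anisoyl chloride
Product: 31 (1R,2S,4R,5S,6S)-2α-acetoxy-6α-(4-methoxybenzoyloxy)-4β-hydroxydauc-8-ene (CNP0171090.1)
Conditions: p-anisoyl chloride, Et3N, DMAP, CH2Cl2, rt → 40 °C
Reagents that add atoms: p-anisoyl chloride, COc1ccc(C(Cl)=O)cc1
Why: DMAP-catalysed acylation with the acid chloride esterifies the single secondary alcohol and leaves the tertiary 4-OH free, which completes the target.

**Compound list**

1 | (R)-4-(tert-butyldimethylsilyloxy)cyclopent-2-en-1-one | O=C1C=C[C@H](O[Si](C)(C)C(C)(C)C)C1 | starting material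
2 | methylmagnesium bromide | C[Mg]Br | starting material
3 | (3R,4R) trimethylsilyl enol ether | C[Si](C)(C)OC1=C[C@@H](C)[C@H](O[Si](C)(C)C(C)(C)C)C1 | intermediate
4 | (R)-4-(tert-butyldimethylsilyloxy)-3-methylcyclopent-2-en-1-one | O=C1C=C(C)[C@H](O[Si](C)(C)C(C)(C)C)C1 | intermediate
5 | (4R)-trans-2,3-dibromo-4-(tert-butyldimethylsilyloxy)-3-methylcyclopentan-1-one (drawn as the anti adduct) | O=C1[C@@H](Br)[C@](C)(Br)[C@H](O[Si](C)(C)C(C)(C)C)C1 | intermediate
6 | (R)-2-bromo-4-(tert-butyldimethylsilyloxy)-3-methylcyclopent-2-en-1-one | O=C1C(Br)=C(C)[C@H](O[Si](C)(C)C(C)(C)C)C1 | intermediate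
7 | isopropylmagnesium chloride | CC(C)[Mg]Cl | starting material
8 | (1R,4R)-2-bromo-4-(tert-butyldimethylsilyloxy)-1-isopropyl-3-methylcyclopent-2-en-1-ol | BrC1=C(C)[C@H](O[Si](C)(C)C(C)(C)C)C[C@@]1(O)C(C)C | intermediate
9 | (1R,4R)-2-bromo-1-isopropyl-3-methylcyclopent-2-ene-1,4-diol | BrC1=C(C)[C@H](O)C[C@@]1(O)C(C)C | intermediate
10 | (R)-3-bromo-4-hydroxy-4-isopropyl-2-methylcyclopent-2-en-1-one | BrC1=C(C)C(=O)C[C@@]1(O)C(C)C | intermediate
11 | (1R,4S)-2-bromo-1-isopropyl-3-methylcyclopent-2-ene-1,4-diol | BrC1=C(C)[C@@H](O)C[C@@]1(O)C(C)C | intermediate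
12 | (1R,4S)-2-bromo-4-(tert-butyldimethylsilyloxy)-1-isopropyl-3-methylcyclopent-2-en-1-ol | BrC1=C(C)[C@@H](O[Si](C)(C)C(C)(C)C)C[C@@]1(O)C(C)C | intermediate
13 | tiglic acid | C/C=C(\C)C(=O)O | starting material
14 | N-tigloylimidazole | C/C=C(\C)C(=O)n1ccnc1 | intermediate
15 | (E)-N-methoxy-N,2-dimethylbut-2-enamide | C/C=C(\C)C(=O)N(C)OC | intermediate
16 | dilithio alkoxide-vinyllithium from 12 | [Li]C1=C(C)[C@@H](O[Si](C)(C)C(C)(C)C)C[C@@]1(O[Li])C(C)C | intermediate
17 | tigloyl cyclopentenyl ketone (3S,5R) | C/C=C(\C)C(=O)C1=C(C)[C@@H](O[Si](C)(C)C(C)(C)C)C[C@@]1(O)C(C)C | intermediate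
18 | disodium alkoxide-dienolate of 17 | C=C/C(C)=C(/O[Na])C1=C(C)[C@@H](O[Si](C)(C)C(C)(C)C)C[C@@]1(O[Na])C(C)C | intermediate
19 | cyclopentenyl trienol silyl ether (key-step precursor) | C=C/C(C)=C(/O[Si](C)(C)C(C)(C)C)C1=C(C)[C@@H](O[Si](C)(C)C(C)(C)C)C[C@@]1(O)C(C)C | intermediate
20 | diiodomethane | ICI | starting material
21 | iodomethylzinc alkoxide of 19 | C=C/C(C)=C(/O[Si](C)(C)C(C)(C)C)C1=C(C)[C@@H](O[Si](C)(C)C(C)(C)C)C[C@@]1(O[Zn]CI)C(C)C | intermediate
22 | cis-divinylcyclopropane (C6 S, C8 R), iodozinc alkoxide | C=C[C@@]1(C)C[C@@]1(O[Si](C)(C)C(C)(C)C)C2=C(C)[C@@H](O[Si](C)(C)C(C)(C)C)C[C@@]2(O[Zn]I)C(C)C | intermediate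
23 | hydroazulene with C8=C9 and C5=C6 silyl enol ether (key-step product) | CC1=CC[C@@]2(C)[C@@H](O[Si](C)(C)C(C)(C)C)C[C@@](O)(C(C)C)C2=C(O[Si](C)(C)C(C)(C)C)C1 | intermediate
24 | C4 triethylsilyl ether of 23 | CC1=CC[C@@]2(C)[C@@H](O[Si](C)(C)C(C)(C)C)C[C@@](O[Si](CC)(CC)CC)(C(C)C)C2=C(O[Si](C)(C)C(C)(C)C)C1 | intermediate
25 | cis-fused (H5 β) C6 ketone | O=C1CC(C)=CC[C@@]2(C)[C@@H](O[Si](C)(C)C(C)(C)C)C[C@@](O[Si](CC)(CC)CC)(C(C)C)[C@@H]12 | intermediate
26 | trans-fused (H5 α) C6 ketone | O=C1CC(C)=CC[C@@]2(C)[C@@H](O[Si](C)(C)C(C)(C)C)C[C@@](O[Si](CC)(CC)CC)(C(C)C)[C@H]12 | intermediate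
27 | 2α,4β-dihydroxydauc-8-en-6-one | O=C1CC(C)=CC[C@@]2(C)[C@@H](O)C[C@@](O)(C(C)C)[C@H]12 | intermediate
28 | 2α-acetoxy-4β-hydroxydauc-8-en-6-one | O=C1CC(C)=CC[C@@]2(C)[C@@H](OC(C)=O)C[C@@](O)(C(C)C)[C@H]12 | intermediate
29 | 2α-acetoxydauc-8-ene-4β,6α-diol | O[C@H]1CC(C)=CC[C@@]2(C)[C@@H](OC(C)=O)C[C@@](O)(C(C)C)[C@H]12 | intermediate
30 | p-anisoyl chloride | COc1ccc(C(Cl)=O)cc1 | starting material
31 | CNP0171090.1 | COc1ccc(C(=O)O[C@H]2CC(C)=CC[C@@]3(C)[C@@H](OC(C)=O)C[C@@](O)(C(C)C)[C@H]23)cc1 | target

**Step count**

Total steps: 18. Longest linear sequence: 17 (steps 1-8 and 10-18).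

**Steps most likely to fail**

1. **Step 12.**
   - What may go wrong: the zinc alkoxide may steer methylene transfer to the allylic C5=C1 bond, or to the wrong face of C6=C8. Zinc iodide may open the siloxycyclopropane. The shift may be slow because C10 has to bond to a fully substituted C1 beside the α silyl ether.
   - Fallback, from 17 back to 23: the carbenoid is anchored on the enolate oxygen itself and the shift is run as an anionic process. LiN(SiMe3)2 (2.2 equiv, THF, −78 °C) gives the dilithium alkoxide-dienolate F1. SmI2/CH2I2 (the samarium-carbenoid cyclopropanol synthesis from enolates) should then address only the enolate bond C6=C8 and give the cis-divinylcyclopropanolate F2. Its oxyanion-accelerated [3,3] shift should run below room temperature to the bicyclic enolate F3. Silylation of O6 with TBSCl and neutral work-up returns to 23.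

2. **Step 14.**
   - What may go wrong: kinetic protonation from the β face may be followed by incomplete equilibration at C5, or the enolate may lose the C4 oxygen by β-elimination during the base treatment.
   - Fallback, from 23 (step 13 omitted) back to 27: the fusion is driven by chelation instead of by base on a silyl ether. Bu4NF/AcOH (THF, −20 °C) gives the cis-fused β-hydroxy ketone F4. MgBr2·OEt2 and iPr2NEt in CH2Cl2 (soft enolisation) then let C5 equilibrate while magnesium bridges O4 and O6. Only the trans-fused epimer allows this six-membered chelate, because there C6 is cis to the 4β-oxygen, so the trans-fused β-hydroxy ketone F5 becomes the sink and the alkoxide is held back from fragmentation. HF·pyridine removes the C2 silyl ether and rejoins the route at 27.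

3. **Step 11.**
   - What may go wrong: the C4 alkoxide may be silylated and the directing group lost, deprotonation may occur at the C1 methyl, or the enol ether geometry may erode.
   - Fallback, from 17 back to 19: the hydroxyl is masked and the enolisation mechanism is changed. N-(trimethylsilyl)imidazole gives the C4 trimethylsilyl ether F6. Soft enolisation with TBSOTf/Et3N (CH2Cl2, −78 → 0 °C) goes through the silyloxocarbenium ion and loss of a C10 proton, as in the making of 1-silyloxy-2-methylbutadienes from tiglic aldehyde, and gives the trimethylsilyl-protected trienol ether F7. K2CO3/MeOH at 0 °C then cleaves only the trimethylsilyl ether and gives 19.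

**Further compounds**

F1 | step 12 | dilithium alkoxide-dienolate of 17 | C=C/C(C)=C(/O[Li])C1=C(C)[C@@H](O[Si](C)(C)C(C)(C)C)C[C@@]1(O[Li])C(C)C
F2 | step 12 | cis-divinylcyclopropanolate (drawn as dilithium salt) | C=C[C@@]1(C)C[C@@]1(O[Li])C2=C(C)[C@@H](O[Si](C)(C)C(C)(C)C)C[C@@]2(O[Li])C(C)C
F3 | step 12 | bicyclic C6 enolate, C4 alkoxide (drawn as dilithium salt) | CC1=CC[C@@]2(C)[C@@H](O[Si](C)(C)C(C)(C)C)C[C@@](O[Li])(C(C)C)C2=C(O[Li])C1
F4 | step 14 | cis-fused 2α-(tert-butyldimethylsilyloxy)-4β-hydroxydauc-8-en-6-one | O=C1CC(C)=CC[C@@]2(C)[C@@H](O[Si](C)(C)C(C)(C)C)C[C@@](O)(C(C)C)[C@@H]12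
F5 | step 14 | trans-fused 2α-(tert-butyldimethylsilyloxy)-4β-hydroxydauc-8-en-6-one | O=C1CC(C)=CC[C@@]2(C)[C@@H](O[Si](C)(C)C(C)(C)C)C[C@@](O)(C(C)C)[C@H]12
F6 | step 11 | C4 trimethylsilyl ether of 17 | C/C=C(\C)C(=O)C1=C(C)[C@@H](O[Si](C)(C)C(C)(C)C)C[C@@]1(O[Si](C)(C)C)C(C)C
F7 | step 11 | C4 trimethylsilyl ether of 19 | C=C/C(C)=C(/O[Si](C)(C)C(C)(C)C)C1=C(C)[C@@H](O[Si](C)(C)C(C)(C)C)C[C@@]1(O[Si](C)(C)C)C(C)C
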